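**Plan**

- Retrosynthesis: in each alkaloid arm the N2'–C1' and N2'–C3' bonds are cut first (N-methyl lactam, then Beckmann retron: nitrogen excised, C1' joined to C3'). Next C1'–C3', C3'–C4' and C4a'–C7a' are cut together (Pauson–Khand retron), then the two styrenyl C=C bonds and the two aryl–C1' bonds. This leaves 6,8-dibromo-(+)-catechin pentakis(MOM) ether and two molecules of (S)-3-methyloct-6-ynal, the latter from (S)-citronellal.
- Forward: the aldehyde chain is made in five steps; two molecules of it are joined to C6 and C8 of ring A by aryllithium addition and dehydrated to (E)-styrenes; one two-fold cyclocarbonylation closes all four carbocycles (two cyclopentanes, two cyclopentenones); the two piperidine rings arise last by ring expansion of the cyclopentanones.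
- Enabling feature: with N2' removed and C1' bonded to C3', each cis-fused cyclopenta[c]pyridine unit (C1' aryl-bearing, N2', C3', C4' methyl, C4a', C5', C6', C7' methyl, C7a') is a cis-bicyclo[3.3.0]octan-3-one. Its C1' aryl, C4' methyl and C7' methyl groups all lie on the convex face, which is what a 1,6-enyne cyclocarbonylation followed by equilibration delivers.
- Stereochemistry: C2/C3 come from (+)-catechin and C7' from (S)-citronellal. C1' and C7a' are set in the key step by suprafacial addition to the (E)-alkene on the face that puts the C7' methyl exo. C4a' is set by hydrogenation to the cis-fused diquinane, C4' by enolate equilibration, and C1' is carried through the Beckmann shift with retention.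

Key step: step 10

Remark: primed locants follow cyclopenta[c]pyridine numbering of each arm and are kept for its carbocyclic precursors (C3' is the carbon delivered by CO). Both arms have the same configuration. MOM = CH2OCH3. Step 8 consumes two molecules of aldehyde 8 per molecule of 11, one for each arm, and every later step acts on both arms at once. The carbinol centres of 13 form as a mixture that is erased in step 9.

**Step 1**
Reactants: 1 (S)-citronellal
Product: 2 (6S)-8,8-dimethoxy-2,6-dimethyloct-2-ene
Conditions: HC(OMe)3, MeOH, PPTS (cat.), rt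
Reagents that add atoms: trimethyl orthoformate, COC(OC)OC; methanol, CO
Why: Acid-catalysed acetalisation with the orthoester as water scavenger masks the aldehyde for the ozonolysis and acetylide steps; the weak acid should not trigger the carbonyl-ene cyclisation of citronellal and the stereocentre is untouched.

**Step 2**
Reactants: 2 (6S)-8,8-dimethoxy-2,6-dimethyloct-2-ene
Product: 4 (4S)-6,6-dimethoxy-4-methylhexanal, via secondary ozonide 3 (not isolated)
Conditions: O3, CH2Cl2, −78 °C; then PPh3, −78 °C → rt
Reagents that add atoms: ozone, [O-][O+]=O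
Why: Ozonolysis of the electron-rich trisubstituted alkene with reductive work-up gives the aldehyde and acetone, the dimethyl acetal being inert at −78 °C.

**Step 3**
Reactants: 4 (4S)-6,6-dimethoxy-4-methylhexanal
Product: 5 (5S)-7,7-dimethoxy-5-methylhept-1-yne
Conditions: dimethyl (1-diazo-2-oxopropyl)phosphonate, K2CO3, MeOH, 0 °C → rt
Reagents that add atoms: dimethyl (1-diazo-2-oxopropyl)phosphonate, COP(=O)(OC)C(=[N+]=[N-])C(C)=O
Why: Ohira–Bestmann (Seyferth–Gilbert) homologation turns the unbranched aldehyde into the terminal alkyne under mildly basic conditions that leave the acetal and the remote stereocentre alone.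

**Step 4**
Reactants: 5 (5S)-7,7-dimethoxy-5-methylhept-1-yne
Product: 7 (6S)-8,8-dimethoxy-6-methyloct-2-yne, via lithium acetylide 6 (not isolated)
Conditions: n-BuLi, THF, −78 °C; then MeI, −78 °C → rt
Reagents that add atoms: iodomethane, CI
Why: Deprotonation of the terminal alkyne and SN2 methylation of the acetylide installs the methyl group that becomes the C4' methyl.

**Step 5**
Reactants: 7 (6S)-8,8-dimethoxy-6-methyloct-2-yne
Product: 8 (3S)-3-methyloct-6-ynal
Conditions: HCl (1 M aq., cat.), THF, rt
Reagents that add atoms: water, O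
Why: Acetal hydrolysis releases the aldehyde, whose stereocentre is β to the carbonyl group and cannot epimerise by enolisation.

**Step 6**
Reactants: 9 (+)-catechin
Product: 10 (+)-catechin pentakis(MOM) ether [(2R,3S)-2-[3,4-bis(methoxymethoxy)phenyl]-3,5,7-tris(methoxymethoxy)chromane]
Conditions: MOMCl (8 equiv), i-Pr2NEt (10 equiv), DMF, 0 → 45 °C
Reagents that add atoms: chloromethyl methyl ether, COCCl
Why: O-Alkylation with the reactive α-chloro ether under amine base protects the four phenols and the C3 alcohol in one operation without the strong base that could open ring C and epimerise C2; MOM ethers tolerate organolithiums, hydrides and bases.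

**Step 7**
Reactants: 10 (+)-catechin pentakis(MOM) ether
Product: 11 6,8-dibromo-(+)-catechin pentakis(MOM) ether
Conditions: NBS (2.1 equiv), CH2Cl2, 0 °C → rt
Reagents that add atoms: N-bromosuccinimide, O=C1CCC(=O)N1Br
Why: Electrophilic aromatic bromination takes the two free positions of the phloroglucinol-type ring A (C8, then C6), which is far more electron-rich than ring B, as is known for O-protected catechins.

**Step 8**
Reactants: 11 6,8-dibromo-(+)-catechin pentakis(MOM) ether; 8 (3S)-3-methyloct-6-ynal (two molecules react, one at C6 and one at C8)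
Product: 13 6,8-bis[(3S)-1-hydroxy-3-methyloct-6-yn-1-yl]-(+)-catechin pentakis(MOM) ether (carbinol epimers), via 6,8-dilithio arene 12 (not isolated)
Conditions: t-BuLi (4.2 equiv), THF, −78 °C; then 8 (2.4 equiv), −78 → −20 °C; H2O
Reagents that add atoms: second molecule of (3S)-3-methyloct-6-ynal 8, O=CC[C@@H](C)CCC#CC
Why: Two-fold bromine–lithium exchange gives the dilithio arene, each carbanion flanked and stabilised by two ortho oxygens, and 1,2-addition of each aryllithium to one molecule of the aldehyde gives the bis(benzylic alcohol), so two molecules of 8 end up in 13; the carbinol configuration is irrelevant because both centres become sp2 in step 9.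

**Step 9**
Reactants: 13 6,8-bis[(3S)-1-hydroxy-3-methyloct-6-yn-1-yl]-(+)-catechin pentakis(MOM) ether
Product: 14 6,8-bis[(1E,3S)-3-methyloct-1-en-6-yn-1-yl]-(+)-catechin pentakis(MOM) ether
Conditions: Burgess reagent (3 equiv), toluene, 60 °C
Reagents that add atoms: none
Why: Burgess dehydration (sulfamate ester, then syn-elimination or E1 loss through the dialkoxy-stabilised benzylic cation) can only remove a C2 hydrogen and should give the conjugated (E)-styrene, the (Z)-isomer being disfavoured by the two ortho substituents; the neutral conditions spare MOM ethers and alkynes.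

**Step 10**
Reactants: 14 6,8-bis[(1E,3S)-3-methyloct-1-en-6-yn-1-yl]-(+)-catechin pentakis(MOM) ether
Product: 16 6,8-bis[(1R,6S,6aS)-3,6-dimethyl-2-oxo-1,2,4,5,6,6a-hexahydropentalen-1-yl]-(+)-catechin pentakis(MOM) ether (primed locants 1'R,7'S,7a'S; C3'=O; C4'=C4a'), via bis(hexacarbonyldicobalt) alkyne complex 15 (not isolated)
Conditions: Co2(CO)8 (2.3 equiv), CH2Cl2, rt; then NMO (12 equiv), 4 Å MS, 0 °C → rt
Reagents that add atoms: dicobalt octacarbonyl (supplies C3' and its oxygen as CO), O=C=[Co](=C=O)(=C=O)(=C=O)[Co](=C=O)(=C=O)(=C=O)=C=O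
Why: Each methyl alkyne is first bound as its Co2(CO)6 complex; N-oxide-induced loss of CO opens a site on cobalt for the tethered (E)-alkene, which inserts into a Co–C bond (forming C4a'–C7a'), CO then inserts and reductive elimination forms C3'–C4' and C1'–C3' and releases the cyclopentenone. The closest known reaction type is the intramolecular Pauson–Khand reaction of hept-1-en-6-ynes that carry a 1,2-disubstituted styrenyl alkene and an internal alkyne, run here on two independent arms of one molecule. In each arm the cyclopentane (C4a'–C5'–C6'–C7'–C7a') closes in a 5-exo mode by bonding the alkene carbon C7a' to the alkyne carbon C4a', and the cyclopentenone (C1'–C3'–C4'–C4a'–C7a') closes by the carbonylative [2+2+1] union of C1' and C4' through the new carbonyl carbon C3'. C1' relative to C7a' follows from suprafacial addition to the (E)-alkene, so the aryl group ends trans to C7', and C7a' relative to C7' is controlled by the allylic (S)-methyl group, which takes the exo position anti to the cobalt-bound, aryl-bearing C1' in the cobaltacycle. The step needs facial selectivity with respect to C7' and pairing of each alkyne with its own alkene: the first is secured by the citronellal-derived centre next to the reacting alkene carbon together with the bulk at C1', the second by the three-atom tether, which permits only the 1,6-enyne mode. C1' remains epimerisable (α to the ketone) and settles on the convex face, so only the C7a'/C7' relationship has to be won kinetically.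

**Step 11**
Reactants: 16 bis-enone
Product: 18 6,8-bis[(1R,3R,3aS,6S,6aR)-3,6-dimethyl-2-oxooctahydropentalen-1-yl]-(+)-catechin pentakis(MOM) ether (1'R,4'R,4a'S,7'S,7a'R; aryl and both methyl groups on the convex face), via C4'-epimeric bis-ketone 17 (not isolated)
Conditions: H2 (4 atm), Pd/C (10%), EtOAc, rt; filtration; then K2CO3, MeOH, rt
Reagents that add atoms: none
Why: Heterogeneous hydrogenation adds both hydrogens to the tetrasubstituted enone on the face of H-7a', the only addition that leads to the unstrained cis-fused bicyclo[3.3.0]octanone (sets C4a'), leaving the C4' methyl endo in 17; K2CO3/MeOH then epimerises C4' through the enolate to the convex face while C1' stays exo, and MOM ethers, arenes and the benzylic ether of ring C are not hydrogenolysed under these conditions.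

**Step 12**
Reactants: 18 all-exo bis-ketone
Product: 19 bis-oxime, 6,8-bis[(1R,2E,3R,3aS,6S,6aR)-2-(hydroxyimino)-3,6-dimethyloctahydropentalen-1-yl]-(+)-catechin pentakis(MOM) ether (each OH anti to C1')
Conditions: NH2OH·HCl, pyridine, EtOH, 70 °C
Reagents that add atoms: hydroxylamine hydrochloride, Cl.NO
Why: Oxime condensation of the cyclopentanones; under these equilibrating conditions the hydroxyl group should settle on the side of the smaller methyl-bearing C4', anti to the aryl-bearing C1', which is the geometry the next step needs.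

**Step 13**
Reactants: 19 bis-oxime
Product: 21 6,8-bis[(1R,4R,4aS,7S,7aR)-4,7-dimethyl-3-oxooctahydro-1H-cyclopenta[c]pyridin-1-yl]-(+)-catechin pentakis(MOM) ether, via bis(oxime tosylate) 20 (not isolated)
Conditions: TsCl, Et3N, DMAP (cat.), CH2Cl2, 0 °C → rt; then NaHCO3, THF/H2O, 50 °C
Reagents that add atoms: water, O
Why: Beckmann rearrangement of the oxime sulfonate: the C1'–C3' bond anti to the leaving group shifts to nitrogen with retention at C1' and water captures the nitrilium carbon as the lactam carbonyl, so nitrogen is inserted between C1' and C3' under non-acidic conditions that MOM ethers tolerate.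

**Step 14**
Reactants: 21 bis-lactam
Product: 22 6,8-bis[(1R,4R,4aS,7S,7aR)-2,4,7-trimethyl-3-oxooctahydro-1H-cyclopenta[c]pyridin-1-yl]-(+)-catechin pentakis(MOM) ether
Conditions: NaH (2.4 equiv), MeI, THF/DMF, 0 °C → rt
Reagents that add atoms: iodomethane, CI
Why: N-Alkylation of the lactam sodium amidates with iodomethane; a slight excess of NaH removes only the amide protons, so C4' (α to the carbonyl group) is not enolised.

**Step 15**
Reactants: 22 bis(N-methyl lactam)
Product: 23 6,8-bis[(1R,4R,4aR,7S,7aR)-2,4,7-trimethyloctahydro-1H-cyclopenta[c]pyridin-1-yl]-(+)-catechin pentakis(MOM) ether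
Conditions: LiAlH4, THF, reflux
Reagents that add atoms: none
Why: LiAlH4 reduces the tertiary lactams to the tertiary amines (C3' becomes CH2) without touching MOM ethers, arenes or any stereocentre.

**Step 16**
Reactants: 23 bis-amine pentakis(MOM) ether
Product: 24 target, (2R,3S)-2-(3,4-dihydroxyphenyl)-6,8-bis[(1R,4R,4aR,7S,7aR)-2,4,7-trimethyloctahydro-1H-cyclopenta[c]pyridin-1-yl]chromane-3,5,7-triol
Conditions: HCl (1.5 M in MeOH), rt; then NaHCO3 (aq.)
Reagents that add atoms: none
Why: Acid-catalysed transacetalisation to methanol removes the four aryl and the one alkyl MOM ether while the amines are protected as ammonium ions; room temperature is kept so that the benzylic C1'–N bonds next to the freed phenols do not ionise.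

**Compound list**

1 | (S)-citronellal, (3S)-3,7-dimethyloct-6-enal | O=CC[C@@H](C)CCC=C(C)C | starting material
2 | (6S)-8,8-dimethoxy-2,6-dimethyloct-2-ene | COC(OC)C[C@@H](C)CCC=C(C)C | intermediate
3 | secondary ozonide (1,2,4-trioxolane) of 2, not isolated | COC(OC)C[C@@H](C)CCC1OOC(C)(C)O1 | intermediate
4 | (4S)-6,6-dimethoxy-4-methylhexanal | COC(OC)C[C@@H](C)CCC=O | intermediate
5 | (5S)-7,7-dimethoxy-5-methylhept-1-yne | COC(OC)C[C@@H](C)CCC#C | intermediate
6 | lithium acetylide of 5, not isolated | COC(OC)C[C@@H](C)CCC#C[Li] | intermediate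
7 | (6S)-8,8-dimethoxy-6-methyloct-2-yne | COC(OC)C[C@@H](C)CCC#CC | intermediate
8 | (3S)-3-methyloct-6-ynal | O=CC[C@@H](C)CCC#CC | intermediate
9 | (+)-catechin, (2R,3S) | Oc1cc(O)c2c(c1)O[C@H](c1ccc(O)c(O)c1)[C@@H](O)C2 | starting material
10 | (+)-catechin pentakis(methoxymethyl) ether | COCOc1cc(OCOC)c2c(c1)O[C@H](c1ccc(OCOC)c(OCOC)c1)[C@@H](OCOC)C2 | intermediate
11 | 6,8-dibromo-(+)-catechin pentakis(MOM) ether | COCOc1c(Br)c(OCOC)c2c(c1Br)O[C@H](c1ccc(OCOC)c(OCOC)c1)[C@@H](OCOC)C2 | intermediate
12 | 6,8-dilithio-(+)-catechin pentakis(MOM) ether, not isolated | COCOc1c([Li])c(OCOC)c2c(c1[Li])O[C@H](c1ccc(OCOC)c(OCOC)c1)[C@@H](OCOC)C2 | intermediate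
13 | 6,8-bis[(3S)-1-hydroxy-3-methyloct-6-yn-1-yl]-(+)-catechin pentakis(MOM) ether, both epimers at each carbinol carbon | COCOc1c(C(O)C[C@@H](C)CCC#CC)c(OCOC)c2c(c1C(O)C[C@@H](C)CCC#CC)O[C@H](c1ccc(OCOC)c(OCOC)c1)[C@@H](OCOC)C2 | intermediate
14 | 6,8-bis[(1E,3S)-3-methyloct-1-en-6-yn-1-yl]-(+)-catechin pentakis(MOM) ether | c1(/C=C/[C@@H](C)CCC#CC)c(OCOC)c2c(c(/C=C/[C@@H](C)CCC#CC)c1OCOC)O[C@H](c1ccc(OCOC)c(OCOC)c1)[C@@H](OCOC)C2 | intermediate
15 | 14 with each C6≡C7 triple bond bridging a Co2(CO)6 unit (zerovalent cobalt), not isolated | c1(/C=C/[C@@H](C)CCC67C8(C)[Co]6(=C=O)(=C=O)(=C=O)[Co]78(=C=O)(=C=O)=C=O)c(OCOC)c2c(c(/C=C/[C@@H](C)CCC67C8(C)[Co]6(=C=O)(=C=O)(=C=O)[Co]78(=C=O)(=C=O)=C=O)c1OCOC)O[C@H](c1ccc(OCOC)c(OCOC)c1)[C@@H](OCOC)C2 | intermediate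
16 | 6,8-bis[(1R,6S,6aS)-3,6-dimethyl-2-oxo-1,2,4,5,6,6a-hexahydropentalen-1-yl]-(+)-catechin pentakis(MOM) ether (aryl cis to H-7a', C7' methyl cis to H-7a') | c1([C@@H]3C(=O)C(C)=C4CC[C@H](C)[C@@H]34)c(OCOC)c2c(c([C@@H]3C(=O)C(C)=C4CC[C@H](C)[C@@H]34)c1OCOC)O[C@H](c1ccc(OCOC)c(OCOC)c1)[C@@H](OCOC)C2 | intermediate
17 | cis-fused bis-ketone with endo C4' methyl, arms (1R,3S,3aS,6S,6aR)-3,6-dimethyl-2-oxooctahydropentalen-1-yl, not isolated | C[C@@H]1C(=O)[C@@H](c2c(OCOC)c3c(c([C@H]4[C@H]5[C@H](CC[C@@H]5C)[C@H](C)C4=O)c2OCOC)O[C@H](c2ccc(OCOC)c(OCOC)c2)[C@@H](OCOC)C3)[C@H]2[C@@H]1CC[C@@H]2C | intermediate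
18 | all-exo cis-fused bis-ketone, arms (1R,3R,3aS,6S,6aR)-3,6-dimethyl-2-oxooctahydropentalen-1-yl | C[C@H]1C(=O)[C@@H](c2c(OCOC)c3c(c([C@H]4[C@H]5[C@H](CC[C@@H]5C)[C@@H](C)C4=O)c2OCOC)O[C@H](c2ccc(OCOC)c(OCOC)c2)[C@@H](OCOC)C3)[C@H]2[C@@H]1CC[C@@H]2C | intermediate
19 | bis-(E)-oxime of 18, each OH anti to C1' | C[C@H]1/C(=N\O)[C@@H](c2c(OCOC)c3c(c([C@H]4[C@H]5[C@H](CC[C@@H]5C)[C@@H](C)/C4=N\O)c2OCOC)O[C@H](c2ccc(OCOC)c(OCOC)c2)[C@@H](OCOC)C3)[C@H]2[C@@H]1CC[C@@H]2C | intermediate
20 | bis(O-tosyl oxime) of 18, not isolated | C[C@H]1/C(=N\OS(=O)(=O)c6ccc(C)cc6)[C@@H](c2c(OCOC)c3c(c([C@H]4[C@H]5[C@H](CC[C@@H]5C)[C@@H](C)/C4=N\OS(=O)(=O)c6ccc(C)cc6)c2OCOC)O[C@H](c2ccc(OCOC)c(OCOC)c2)[C@@H](OCOC)C3)[C@H]2[C@@H]1CC[C@@H]2C | intermediate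
21 | bis-lactam, arms (1R,4R,4aS,7S,7aR)-4,7-dimethyl-3-oxooctahydro-1H-cyclopenta[c]pyridin-1-yl | C[C@H]1C(=O)N[C@@H](c2c(OCOC)c3c(c([C@H]4[C@H]5[C@H](CC[C@@H]5C)[C@@H](C)C(=O)N4)c2OCOC)O[C@H](c2ccc(OCOC)c(OCOC)c2)[C@@H](OCOC)C3)[C@H]2[C@@H]1CC[C@@H]2C | intermediate
22 | bis(N-methyl lactam), arms (1R,4R,4aS,7S,7aR)-2,4,7-trimethyl-3-oxooctahydro-1H-cyclopenta[c]pyridin-1-yl | C[C@H]1C(=O)N(C)[C@@H](c2c(OCOC)c3c(c([C@H]4[C@H]5[C@H](CC[C@@H]5C)[C@@H](C)C(=O)N4C)c2OCOC)O[C@H](c2ccc(OCOC)c(OCOC)c2)[C@@H](OCOC)C3)[C@H]2[C@@H]1CC[C@@H]2C | intermediate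
23 | bis-amine pentakis(MOM) ether, arms (1R,4R,4aR,7S,7aR)-2,4,7-trimethyloctahydro-1H-cyclopenta[c]pyridin-1-yl | C[C@H]1CN(C)[C@@H](c2c(OCOC)c3c(c([C@H]4[C@H]5[C@H](CC[C@@H]5C)[C@@H](C)CN4C)c2OCOC)O[C@H](c2ccc(OCOC)c(OCOC)c2)[C@@H](OCOC)C3)[C@H]2[C@@H]1CC[C@@H]2C | intermediate
24 | CNP0284716.2, (2R,3S)-2-(3,4-dihydroxyphenyl)-6,8-bis[(1R,4R,4aR,7S,7aR)-2,4,7-trimethyloctahydro-1H-cyclopenta[c]pyridin-1-yl]chromane-3,5,7-triol | C[C@H]1CN(C)[C@@H](c2c(O)c3c(c([C@H]4[C@H]5[C@H](CC[C@@H]5C)[C@@H](C)CN4C)c2O)O[C@H](c2ccc(O)c(O)c2)[C@@H](O)C3)[C@H]2[C@@H]1CC[C@@H]2C | target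

**Step count**

Total: 16 steps. Longest linear sequence: 14 steps (from 1 through steps 1–5 and 8–16); the catechin branch (steps 6–7) joins at step 8.

**Steps most likely to fail, with fallbacks**

1. Step 10 (two-fold cyclocarbonylation). The second, more crowded arm may insert its alkene slowly so that decomplexation competes, and the allylic methyl group may discriminate the two alkene faces only partly, so that arms closed on the other face (epimeric at both C1' and C7a') build up. The fallback gives up kinetic face control and replaces it by a thermodynamic correction. Setting out from 14, the cyclocarbonylation is forced to full conversion under sulfide-promoted thermal conditions (Co2(CO)8, n-BuSMe, 1,2-dichloroethane, 83 °C) whatever the facial outcome. The crude product, in the limit the bis-enone with both arms closed on the opposite face, the 1',7a'-bis-epimeric bis-enone F1, is then warmed with NaOMe in MeOH (50 °C). C1' epimerises through the α'-enolate and C7a' through the γ-deprotonated extended dienolate (deconjugation and reconjugation of the enone). Because C7' is fixed and both the aryl group and the C7' methyl group prefer to be trans to their ring neighbours, the mixture should drain to 16, where the route is rejoined.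

2. Step 13 (Beckmann rearrangement). Ionisation of the oxime sulfonate may end in heterolysis of the C1'–C3' bond (fragmentation to a nitrile and a trialkoxybenzyl cation) instead of the 1,2-shift, with loss of the C1' configuration; slow hydration of the strained six-membered nitrilium gives this pathway time. The fallback sets out from bis-oxime 19 and uses a reductive ring expansion with i-Bu2AlH (excess, CH2Cl2, 0 °C → rt). The aluminium-bound oximate rearranges with the same anti migration of C1', and the resulting imine is reduced at once by the same reagent, so no nitrilium has to wait for water. This should give the bis(secondary amine) F2 with C3' already at the methylene level. Reductive methylation of F2 (aqueous CH2O, NaBH(OAc)3, 1,2-dichloroethane, rt) then returns to the route at 23, bypassing 20–22.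

3. Step 11 (enone saturation). Hydrogen has to reach the face of each tetrasubstituted enone that also carries the aryl and C7' methyl groups; uptake may be slow, and palladium may move the double bond (to C4a'=C7a' or into the other ring) before reduction, which would scramble C7a'. The fallback sets out from 16 and uses a homogeneous radical conjugate reduction by hydrogen-atom transfer: Mn(dpm)3 (tris(dipivaloylmethanato)manganese, trivalent manganese, catalytic), PhSiH3, i-PrOH, rt. It places a hydrogen atom on C4a' only, needs no adsorption of an alkene face and cannot isomerise the alkene; the cis ring fusion is favoured by strain. The crude ketone is equilibrated with K2CO3/MeOH exactly as in step 11, and the route is rejoined at 18. No compound outside the list is made (F0).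

**Further compounds**

F1 | step 10 | 1',7a'-bis-epimeric bis-enone, 6,8-bis[(1S,6S,6aR)-3,6-dimethyl-2-oxo-1,2,4,5,6,6a-hexahydropentalen-1-yl]-(+)-catechin pentakis(MOM) ether | c1([C@H]3C(=O)C(C)=C4CC[C@H](C)[C@H]34)c(OCOC)c2c(c([C@H]3C(=O)C(C)=C4CC[C@H](C)[C@H]34)c1OCOC)O[C@H](c1ccc(OCOC)c(OCOC)c1)[C@@H](OCOC)C2
F2 | step 13 | bis(secondary amine), 6,8-bis[(1R,4R,4aR,7S,7aR)-4,7-dimethyloctahydro-1H-cyclopenta[c]pyridin-1-yl]-(+)-catechin pentakis(MOM) ether | C[C@H]1CN[C@@H](c2c(OCOC)c3c(c([C@H]4[C@H]5[C@H](CC[C@@H]5C)[C@@H](C)CN4)c2OCOC)O[C@H](c2ccc(OCOC)c(OCOC)c2)[C@@H](OCOC)C3)[C@H]2[C@@H]1CC[C@@H]2C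
F0 | step 11 | none | none
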